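**Strategy.** Everything rests on the C3a–C4 bond of the cyclohexene. In benzofuranone numbering, C3a=C3–O–C6–C5=C4 is an allyl vinyl ether held inside a dihydropyran, and its ester-bearing enol ether carbon C3 later becomes the methylidene lactone. One thermal, ester-accelerated Claisen shift through a boat-shaped, bicyclo[2.2.2]-like array closes the carbocycle, creates the tetrasubstituted C5=C6 alkene and sets C3a and C4 from the C6/C7a relationship of the pyran and the E silyl enol ether. The precursor is a 2-methyl-2-alkenyl-4-(4-methoxybenzyloxy)-3,4-dihydro-2H-pyran-6-carboxylate, built from a Cu(OTf)2–bis(oxazoline) hetero-Diels–Alder adduct and a citronellal-derived enol silane.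

Key step: step 11

Assumption: the (S,S)-ligand is assigned from the square-planar chelate model (attack on the oxadiene face remote from the tert-butyl group, giving 4R); if the adduct proved to be the antipode, the (R,R)-ligand would be used and nothing else changes.
Assumption: (R)-2-methylbutanoic acid of high enantiomeric purity is taken as purchasable.

Step 1
Reactants: 1 4-methoxybenzyl alcohol; 2 butyl vinyl ether
Product: 3 4-methoxybenzyl vinyl ether
Conditions: Pd(OCOCF3)2 (0.5 mol%), 4,7-diphenyl-1,10-phenanthroline (0.5 mol%), Et3N (cat.), neat 2 (20 equiv), 75 °C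
Reagents that add atoms: none
Why: Palladium-catalysed transfer vinylation (transetherification) of a primary alcohol by an excess of an alkyl vinyl ether is a standard entry to vinyl ethers and forms no stereocentre.

Step 2
Reactants: 3 4-methoxybenzyl vinyl ether; 4 methyl chlorooxoacetate
Product: 5 methyl (3E)-4-[(4-methoxybenzyl)oxy]-2-oxobut-3-enoate
Conditions: pyridine (1.2 equiv), CH2Cl2, 0 °C → rt
Reagents that add atoms: none
Why: Electrophilic acylation of the enol ether at its β-carbon by the acid chloride, followed by loss of HCl to pyridine, should give the push–pull enone in its more stable E geometry, as in the known preparation of 4-alkoxy-2-oxobut-3-enoates.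

Step 3
Reactants: 5 methyl (3E)-4-[(4-methoxybenzyl)oxy]-2-oxobut-3-enoate; 6 2-methoxypropene
Product: 7 methyl (2R,4R)-2-methoxy-4-[(4-methoxybenzyl)oxy]-2-methyl-3,4-dihydro-2H-pyran-6-carboxylate
Conditions: Cu(OTf)2 (5 mol%), (S,S)-2,2′-isopropylidenebis(4-tert-butyl-2-oxazoline) (5.5 mol%), 3 Å MS, THF, −78 → −40 °C
Reagents that add atoms: none
Why: Inverse-electron-demand hetero-Diels–Alder reaction of the keto ester, chelated through both carbonyl oxygens to the square-planar copper bis(oxazoline) complex, in which the ligand shields one face of the oxadiene so that C4 of the pyran (C7a of the target) is formed R, while the ketal centre set by the endo rule is erased in step 9.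

Step 4
Reactants: 8 (S)-citronellal
Product: 9 (6S)-8,8-dimethoxy-2,6-dimethyloct-2-ene
Conditions: HC(OMe)3, MeOH, PPTS (cat.), rt
Reagents that add atoms: trimethyl orthoformate, COC(OC)OC; methanol, CO
Why: Acid-catalysed acetalisation, with the orthoformate as water scavenger, masks the aldehyde under conditions mild enough to avoid the carbonyl-ene cyclisation of citronellal and leaves the stereocentre untouched.

Step 5
Reactants: 9 (6S)-8,8-dimethoxy-2,6-dimethyloct-2-ene
Product: 11 (4S)-6,6-dimethoxy-4-methylhexan-1-ol, via acetal aldehyde 10 (not isolated)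
Conditions: O3, CH2Cl2/MeOH (3:1), NaHCO3, −78 °C; then NaBH4, −78 °C → rt
Reagents that add atoms: ozone, [O-][O+]=O
Why: Ozonolysis of the only alkene followed by borohydride reduction in the same flask should give the primary alcohol, the buffered acetal being inert.

Step 6
Reactants: 11 (4S)-6,6-dimethoxy-4-methylhexan-1-ol
Product: 12 tert-butyl{[(4S)-6,6-dimethoxy-4-methylhexyl]oxy}diphenylsilane
Conditions: TBDPSCl, imidazole, CH2Cl2, rt
Reagents that add atoms: tert-butyl(chloro)diphenylsilane, CC(C)(C)[Si](Cl)(c1ccccc1)c1ccccc1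
Why: Standard imidazole-mediated silylation of a primary alcohol installs the most acid-stable common silyl ether.

Step 7
Reactants: 12 tert-butyl{[(4S)-6,6-dimethoxy-4-methylhexyl]oxy}diphenylsilane
Product: 13 (3S)-6-[(tert-butyldiphenylsilyl)oxy]-3-methylhexanal
Conditions: p-TsOH·H2O (cat.), acetone/H2O (9:1), rt
Reagents that add atoms: water, O
Why: Mild acid-catalysed acetal hydrolysis frees the aldehyde while the tert-butyldiphenylsilyl ether survives.

Step 8
Reactants: 13 (3S)-6-[(tert-butyldiphenylsilyl)oxy]-3-methylhexanal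
Product: 14 tert-butyl({(3S)-6-[(tert-butyldiphenylsilyl)oxy]-3-methylhex-1-en-1-yl}oxy)dimethylsilane (E/Z mixture)
Conditions: TBSOTf (1.2 equiv), Et3N (2 equiv), CH2Cl2, 0 °C
Reagents that add atoms: tert-butyldimethylsilyl trifluoromethanesulfonate, CC(C)(C)[Si](C)(C)OS(=O)(=O)C(F)(F)F
Why: Soft enolisation (silyl triflate and tertiary amine) converts the aldehyde into a chromatographable silyl enol ether whose geometry is irrelevant because this carbon is enolised again in step 10.

Step 9
Reactants: 7 methyl (2R,4R)-2-methoxy-4-[(4-methoxybenzyl)oxy]-2-methyl-3,4-dihydro-2H-pyran-6-carboxylate; 14 tert-butyl({(3S)-6-[(tert-butyldiphenylsilyl)oxy]-3-methylhex-1-en-1-yl}oxy)dimethylsilane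
Product: 15 methyl (2S,4R)-2-{(3S)-6-[(tert-butyldiphenylsilyl)oxy]-3-methyl-1-oxohexan-2-yl}-4-[(4-methoxybenzyl)oxy]-2-methyl-3,4-dihydro-2H-pyran-6-carboxylate (both epimers at the aldehyde α-carbon)
Conditions: TMSOTf (0.2 equiv), 2,6-di-tert-butyl-4-methylpyridine (0.3 equiv), CH2Cl2, −78 °C; aq. NaHCO3
Reagents that add atoms: none
Why: Mukaiyama-type ketal substitution, in which the silyl triflate ionises the exocyclic, more basic methoxy group to the tertiary cyclic oxocarbenium ion and the enol silane attacks through its β-carbon along the pseudoaxial trajectory of the half-chair that keeps the C4 ether pseudoequatorial, that is on the face opposite to that ether, so that the quaternary centre (C6 of the target) is formed 2,4-trans, the new aldehyde α-centre being erased in step 10.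

Step 10
Reactants: 15 methyl (2S,4R)-2-{(3S)-6-[(tert-butyldiphenylsilyl)oxy]-3-methyl-1-oxohexan-2-yl}-4-[(4-methoxybenzyl)oxy]-2-methyl-3,4-dihydro-2H-pyran-6-carboxylate
Product: 16 methyl (2S,4R)-2-{(1E,3S)-1-[(tert-butyldimethylsilyl)oxy]-6-[(tert-butyldiphenylsilyl)oxy]-3-methylhex-1-en-2-yl}-4-[(4-methoxybenzyl)oxy]-2-methyl-3,4-dihydro-2H-pyran-6-carboxylate
Conditions: TBSOTf (1.3 equiv), Et3N (3 equiv), CH2Cl2, −78 → 0 °C; chromatography on Et3N-treated silica
Reagents that add atoms: tert-butyldimethylsilyl trifluoromethanesulfonate, CC(C)(C)[Si](C)(C)OS(=O)(=O)C(F)(F)F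
Why: Soft enolisation passes through the O-silylated oxocarbenium ion and not through a free enolate, which would expel the ring oxygen, and allylic strain places the silyloxy group cis to the secondary alkyl branch and trans to the quaternary pyran carbon, which is the E enol ether.

Step 11
Reactants: 16 methyl (2S,4R)-2-{(1E,3S)-1-[(tert-butyldimethylsilyl)oxy]-6-[(tert-butyldiphenylsilyl)oxy]-3-methylhex-1-en-2-yl}-4-[(4-methoxybenzyl)oxy]-2-methyl-3,4-dihydro-2H-pyran-6-carboxylate
Product: 17 methyl 2-{(1R,2R,6R)-2-[(tert-butyldimethylsilyl)oxy]-3-{(2S)-5-[(tert-butyldiphenylsilyl)oxy]pentan-2-yl}-6-[(4-methoxybenzyl)oxy]-4-methylcyclohex-3-en-1-yl}-2-oxoacetate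
Conditions: degassed PhMe (0.02 M), 2,6-di-tert-butyl-4-methylpyridine (10 mol%), silylated sealed tube, 130 °C
Reagents that add atoms: none
Why: A concerted, suprafacial [3,3]-sigmatropic shift of the allyl vinyl ether C3a=C3–O–C6–C5=C4 (target numbering, O being the pyran oxygen) forms the C3a–C4 bond as the ring O–C6 bond breaks, leaving the C3 ketone and the C5=C6 alkene. The closest known reactions are the Gosteli–Claisen rearrangement of 2-alkoxycarbonyl allyl vinyl ethers and the thermal Claisen conversion of 2-alkenyl-3,4-dihydro-2H-pyrans into 4-acylcyclohexenes, and here the ester on the vinyl ether and the silyloxy donor on the allyl terminus should both lower the barrier. The carbocycle closes because the C7–C7a tether holds C6 and C3a 1,4 across the pericyclic array, which forces a boat in which the three two-atom bridges make a bicyclo[2.2.2]octane-like transition state, the enol ether alkene C5=C4 ending up inside the new six-membered ring and the vinyl ether alkene outside it. C3a is controlled by the quaternary centre C6, since the arm can reach C3a only on the pyran face it occupies, which is trans to the C7a ether, so that the keto ester chain ends up cis to that ether. C4 is controlled by the enol ether geometry, since in the E isomer hydrogen takes the inside position under the tether and the silyloxy group points to the O–C3 bridge, hence cis to the keto ester. The step needs stereospecificity (no heterolysis to a silyloxyallyl cation and an enolate) and survival of the epimerisable α-keto ester, which the acid-free, weakly buffered thermal conditions and the built-in activation should secure, while any Z enol ether, with its silyloxy group under the tether, should react far more slowly.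

Step 12
Reactants: 17 methyl 2-{(1R,2R,6R)-2-[(tert-butyldimethylsilyl)oxy]-3-{(2S)-5-[(tert-butyldiphenylsilyl)oxy]pentan-2-yl}-6-[(4-methoxybenzyl)oxy]-4-methylcyclohex-3-en-1-yl}-2-oxoacetate
Product: 18 methyl 2-{(1R,2R,6R)-2-[(tert-butyldimethylsilyl)oxy]-3-{(2S)-5-[(tert-butyldiphenylsilyl)oxy]pentan-2-yl}-6-[(4-methoxybenzyl)oxy]-4-methylcyclohex-3-en-1-yl}prop-2-enoate
Conditions: Cp2Ti(μ-Cl)(μ-CH2)AlMe2 (1.1 equiv), pyridine (cat.), THF/PhMe, −40 → 0 °C
Reagents that add atoms: Cp2Ti(μ-Cl)(μ-CH2)AlMe2 (Tebbe reagent), C[Al-]1(C)C[Ti]([Cl+]1)(C1C=CC=C1)C1C=CC=C1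
Why: Tebbe methylenation, in which the non-basic titanium methylidene undergoes [2+2] addition and cycloreversion at the ketone, much more electrophilic than the adjacent ester, so that the ring carbon next to the ketone is not enolised and the all-cis triad is kept.

Step 13
Reactants: 18 methyl 2-{(1R,2R,6R)-2-[(tert-butyldimethylsilyl)oxy]-3-{(2S)-5-[(tert-butyldiphenylsilyl)oxy]pentan-2-yl}-6-[(4-methoxybenzyl)oxy]-4-methylcyclohex-3-en-1-yl}prop-2-enoate
Product: 20 (3aR,4R,7aR)-4-[(tert-butyldimethylsilyl)oxy]-5-{(2S)-5-[(tert-butyldiphenylsilyl)oxy]pentan-2-yl}-6-methyl-3-methylidene-3a,4,7,7a-tetrahydro-1-benzofuran-2(3H)-one, via hydroxy ester 19 (not isolated)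
Conditions: DDQ (1.3 equiv), CH2Cl2/pH 7 buffer, 0 °C → rt; then PPTS (cat.), PhMe, 50 °C
Reagents that add atoms: none
Why: Oxidative cleavage of the 4-methoxybenzyl ether by DDQ frees the C7a hydroxyl, which is cis to the acrylate and closes the γ-lactone by acid-catalysed transesterification, and only this lactone can form because the C4 oxygen is still silylated.

Step 14
Reactants: 20 (3aR,4R,7aR)-4-[(tert-butyldimethylsilyl)oxy]-5-{(2S)-5-[(tert-butyldiphenylsilyl)oxy]pentan-2-yl}-6-methyl-3-methylidene-3a,4,7,7a-tetrahydro-1-benzofuran-2(3H)-one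
Product: 21 (3aS,4R,7aR)-5-{(2S)-5-[(tert-butyldiphenylsilyl)oxy]pentan-2-yl}-4-hydroxy-6-methyl-3-methylidene-3a,4,7,7a-tetrahydro-1-benzofuran-2(3H)-one
Conditions: CSA (0.3 equiv), MeOH/CH2Cl2 (1:1), 0 °C → rt
Reagents that add atoms: none
Why: Acid-catalysed methanolysis discriminates the two silyl ethers by their known acid stability, the tert-butyldimethylsilyl ether being far more labile than the tert-butyldiphenylsilyl ether, so that only the C4 hydroxyl is freed (the change of the C3a descriptor is formal).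

Step 15
Reactants: 21 (3aS,4R,7aR)-5-{(2S)-5-[(tert-butyldiphenylsilyl)oxy]pentan-2-yl}-4-hydroxy-6-methyl-3-methylidene-3a,4,7,7a-tetrahydro-1-benzofuran-2(3H)-one; 22 (R)-2-methylbutanoic acid
Product: 24 (3aR,4R,7aR)-5-{(2S)-5-[(tert-butyldiphenylsilyl)oxy]pentan-2-yl}-6-methyl-3-methylidene-2-oxo-2,3,3a,4,7,7a-hexahydro-1-benzofuran-4-yl (2R)-2-methylbutanoate, via mixed anhydride 23 (not isolated)
Conditions: 22, 2,4,6-trichlorobenzoyl chloride, Et3N, THF, rt; then 21, DMAP, PhMe, rt
Reagents that add atoms: none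
Why: Yamaguchi esterification, in which DMAP attacks the mixed anhydride at its less hindered aliphatic carbonyl and the acylpyridinium ion acylates the hindered secondary alcohol with retention at C4 and without enolising the α-centre of the acid.

Step 16
Reactants: 24 (3aR,4R,7aR)-5-{(2S)-5-[(tert-butyldiphenylsilyl)oxy]pentan-2-yl}-6-methyl-3-methylidene-2-oxo-2,3,3a,4,7,7a-hexahydro-1-benzofuran-4-yl (2R)-2-methylbutanoate
Product: 25 (3aR,4R,7aR)-5-[(2S)-5-hydroxypentan-2-yl]-6-methyl-3-methylidene-2-oxo-2,3,3a,4,7,7a-hexahydro-1-benzofuran-4-yl (2R)-2-methylbutanoate (CNP0291605.3)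
Conditions: HF·pyridine, pyridine, THF, 0 °C → rt
Reagents that add atoms: none
Why: Fluoride-mediated cleavage of the primary silyl ether under buffered, weakly acidic conditions should spare the methylidene lactone, the allylic ester and all stereocentres.

**Compound list**

1 | 4-methoxybenzyl alcohol | COc1ccc(CO)cc1 | starting material
2 | butyl vinyl ether | C=COCCCC | starting material
3 | 4-methoxybenzyl vinyl ether | C=COCc1ccc(OC)cc1 | intermediate
4 | methyl chlorooxoacetate | COC(=O)C(Cl)=O | starting material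
5 | methyl (3E)-4-[(4-methoxybenzyl)oxy]-2-oxobut-3-enoate | COC(=O)C(=O)/C=C/OCc1ccc(OC)cc1 | intermediate
6 | 2-methoxypropene | COC(C)=C | starting material
7 | methyl (2R,4R)-2-methoxy-4-[(4-methoxybenzyl)oxy]-2-methyl-3,4-dihydro-2H-pyran-6-carboxylate (methoxy cis to the benzylic ether) | COC(=O)C1=C[C@H](OCc2ccc(OC)cc2)C[C@](C)(OC)O1 | intermediate
8 | (S)-citronellal | C[C@@H](CCC=C(C)C)CC=O | starting material
9 | (6S)-8,8-dimethoxy-2,6-dimethyloct-2-ene | C[C@@H](CCC=C(C)C)CC(OC)OC | intermediate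
10 | (4S)-6,6-dimethoxy-4-methylhexanal | C[C@@H](CCC=O)CC(OC)OC | intermediate
11 | (4S)-6,6-dimethoxy-4-methylhexan-1-ol | C[C@@H](CCCO)CC(OC)OC | intermediate
12 | tert-butyl{[(4S)-6,6-dimethoxy-4-methylhexyl]oxy}diphenylsilane | C[C@@H](CCCO[Si](c1ccccc1)(c1ccccc1)C(C)(C)C)CC(OC)OC | intermediate
13 | (3S)-6-[(tert-butyldiphenylsilyl)oxy]-3-methylhexanal | C[C@@H](CCCO[Si](c1ccccc1)(c1ccccc1)C(C)(C)C)CC=O | intermediate
14 | tert-butyl({(3S)-6-[(tert-butyldiphenylsilyl)oxy]-3-methylhex-1-en-1-yl}oxy)dimethylsilane (E/Z mixture) | C[C@@H](CCCO[Si](c1ccccc1)(c1ccccc1)C(C)(C)C)C=CO[Si](C)(C)C(C)(C)C | intermediate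
15 | methyl (2S,4R)-2-{(3S)-6-[(tert-butyldiphenylsilyl)oxy]-3-methyl-1-oxohexan-2-yl}-4-[(4-methoxybenzyl)oxy]-2-methyl-3,4-dihydro-2H-pyran-6-carboxylate (both epimers at the aldehyde α-carbon) | COC(=O)C1=C[C@H](OCc2ccc(OC)cc2)C[C@](C)(O1)C(C=O)[C@@H](C)CCCO[Si](c3ccccc3)(c4ccccc4)C(C)(C)C | intermediate
16 | methyl (2S,4R)-2-{(1E,3S)-1-[(tert-butyldimethylsilyl)oxy]-6-[(tert-butyldiphenylsilyl)oxy]-3-methylhex-1-en-2-yl}-4-[(4-methoxybenzyl)oxy]-2-methyl-3,4-dihydro-2H-pyran-6-carboxylate | COC(=O)C1=C[C@H](OCc2ccc(OC)cc2)C[C@](C)(O1)/C(=C/O[Si](C)(C)C(C)(C)C)[C@@H](C)CCCO[Si](c3ccccc3)(c4ccccc4)C(C)(C)C | intermediate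
17 | methyl 2-{(1R,2R,6R)-2-[(tert-butyldimethylsilyl)oxy]-3-{(2S)-5-[(tert-butyldiphenylsilyl)oxy]pentan-2-yl}-6-[(4-methoxybenzyl)oxy]-4-methylcyclohex-3-en-1-yl}-2-oxoacetate | COC(=O)C(=O)[C@@H]1[C@H](OCc2ccc(OC)cc2)CC(C)=C([C@@H](C)CCCO[Si](c3ccccc3)(c4ccccc4)C(C)(C)C)[C@@H]1O[Si](C)(C)C(C)(C)C | intermediate
18 | methyl 2-{(1R,2R,6R)-2-[(tert-butyldimethylsilyl)oxy]-3-{(2S)-5-[(tert-butyldiphenylsilyl)oxy]pentan-2-yl}-6-[(4-methoxybenzyl)oxy]-4-methylcyclohex-3-en-1-yl}prop-2-enoate | COC(=O)C(=C)[C@@H]1[C@H](OCc2ccc(OC)cc2)CC(C)=C([C@@H](C)CCCO[Si](c3ccccc3)(c4ccccc4)C(C)(C)C)[C@@H]1O[Si](C)(C)C(C)(C)C | intermediate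
19 | methyl 2-{(1R,2R,6R)-2-[(tert-butyldimethylsilyl)oxy]-3-{(2S)-5-[(tert-butyldiphenylsilyl)oxy]pentan-2-yl}-6-hydroxy-4-methylcyclohex-3-en-1-yl}prop-2-enoate | COC(=O)C(=C)[C@@H]1[C@H](O)CC(C)=C([C@@H](C)CCCO[Si](c2ccccc2)(c3ccccc3)C(C)(C)C)[C@@H]1O[Si](C)(C)C(C)(C)C | intermediate
20 | (3aR,4R,7aR)-4-[(tert-butyldimethylsilyl)oxy]-5-{(2S)-5-[(tert-butyldiphenylsilyl)oxy]pentan-2-yl}-6-methyl-3-methylidene-3a,4,7,7a-tetrahydro-1-benzofuran-2(3H)-one | C=C1C(=O)O[C@@H]2CC(C)=C([C@@H](C)CCCO[Si](c3ccccc3)(c4ccccc4)C(C)(C)C)[C@H](O[Si](C)(C)C(C)(C)C)[C@H]12 | intermediate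
21 | (3aS,4R,7aR)-5-{(2S)-5-[(tert-butyldiphenylsilyl)oxy]pentan-2-yl}-4-hydroxy-6-methyl-3-methylidene-3a,4,7,7a-tetrahydro-1-benzofuran-2(3H)-one | C=C1C(=O)O[C@@H]2CC(C)=C([C@@H](C)CCCO[Si](c3ccccc3)(c4ccccc4)C(C)(C)C)[C@H](O)[C@H]12 | intermediate
22 | (R)-2-methylbutanoic acid | CC[C@@H](C)C(=O)O | starting material
23 | (2R)-2-methylbutanoic 2,4,6-trichlorobenzoic anhydride | CC[C@@H](C)C(=O)OC(=O)c1c(Cl)cc(Cl)cc1Cl | intermediate
24 | (3aR,4R,7aR)-5-{(2S)-5-[(tert-butyldiphenylsilyl)oxy]pentan-2-yl}-6-methyl-3-methylidene-2-oxo-2,3,3a,4,7,7a-hexahydro-1-benzofuran-4-yl (2R)-2-methylbutanoate | C=C1C(=O)O[C@@H]2CC(C)=C([C@@H](C)CCCO[Si](c3ccccc3)(c4ccccc4)C(C)(C)C)[C@H](OC(=O)[C@H](C)CC)[C@H]12 | intermediate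
25 | (3aR,4R,7aR)-5-[(2S)-5-hydroxypentan-2-yl]-6-methyl-3-methylidene-2-oxo-2,3,3a,4,7,7a-hexahydro-1-benzofuran-4-yl (2R)-2-methylbutanoate (CNP0291605.3) | C=C1C(=O)O[C@@H]2CC(C)=C([C@@H](C)CCCO)[C@H](OC(=O)[C@H](C)CC)[C@H]12 | target

Total step count: 16. Longest linear sequence: 13 steps (steps 4 to 16, from (S)-citronellal).

**Steps most likely to fail**

Step 11 (key step). What may go wrong: heterolysis of the allylic O–C6 bond of the pyran to a silyloxyallyl cation and a keto ester enolate, which would cost the stereospecificity; cycloreversion of the dihydropyran at high temperature; or no reaction below the decomposition temperature because of the strain of the enforced boat. The fallback makes the C3a–C4 bond in two ionic stages. It sets out from 16: a catalytic amount of TBSOTf with 2,6-di-tert-butyl-4-methylpyridine in CH2Cl2 at −78 °C should open the pyran by this heterolysis and pass the silyl group to the enolate oxygen, giving the ring-opened enal F1. An intramolecular Mukaiyama aldol addition of the keto ester enol silane to the aldehyde (MgBr2·OEt2 or BF3·OEt2, CH2Cl2, −78 °C, silyl transfer to the aldolate oxygen) then closes the cyclohexene and comes back to the route at 17. In this variant the C3a/C4 configuration would have to be relayed from C7a through a chelated closure and would need to be verified.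

Step 9. What may go wrong: attack of the enol silane on the face of the C7a ether, the sense known for small nucleophiles on alkoxy-substituted six-membered oxocarbenium ions, giving the 2,4-cis quaternary centre; competing loss of the ring oxygen as a keto ester enolate is a second possibility. If the cis sense prevails, the configuration of the ether is exchanged instead of that of C6. The fallback sets out from 5 and 6: the hetero-Diels–Alder reaction is run with the (R,R)-ligand to give ent-ketal F2, and coupling with 14 as in step 9 should give cis-aldehyde F3 (C6 as in 15, C7a inverted). Soft enolisation gives cis-precursor F4, and the Claisen shift, whose outcome at C3a and C4 depends only on C6 and on the enol ether geometry, gives 7a-epi keto ester F5. Tebbe methylenation with Cp2Ti(μ-Cl)(μ-CH2)AlMe2 gives 7a-epi acrylate F6, DDQ gives trans-hydroxy ester F7, which cannot close the cis lactone, and Me3SnOH in 1,2-dichloroethane gives trans-hydroxy acid F8. Mitsunobu lactonisation (PPh3, DIAD, THF) inverts C7a and comes back to the route at 20.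

Step 12. What may go wrong: epimerisation at the ring carbon next to the ketone or β-elimination of one of the flanking ethers through the keto ester enol; methylenation of the ester as well; or Lewis-acid attack on the 4-methoxybenzyl ether. The one-step olefination is then replaced by addition and elimination. Setting out from 17, Me3SiCH2Li/CeCl3 (THF, −78 °C), a non-basic organocerium reagent that adds to ketones and not to esters, should give β-hydroxysilane F9 as a mixture at the new carbinol. KN(SiMe3)2 (THF, 0 °C) then triggers Peterson syn-elimination, the same alkene arising from both carbinol epimers, and the route is rejoined at 18.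

**Further compounds**

F1 | step 11 | methyl (2Z,4R,6Z,8S)-2-[(tert-butyldimethylsilyl)oxy]-11-[(tert-butyldiphenylsilyl)oxy]-7-formyl-4-[(4-methoxybenzyl)oxy]-6,8-dimethylundeca-2,6-dienoate | COC(=O)/C(O[Si](C)(C)C(C)(C)C)=C/[C@H](OCc1ccc(OC)cc1)C/C(C)=C(\C=O)[C@@H](C)CCCO[Si](c1ccccc1)(c1ccccc1)C(C)(C)C
F2 | step 9 | methyl (2S,4S)-2-methoxy-4-[(4-methoxybenzyl)oxy]-2-methyl-3,4-dihydro-2H-pyran-6-carboxylate | COC(=O)C1=C[C@@H](OCc2ccc(OC)cc2)C[C@@](C)(OC)O1
F3 | step 9 | methyl (2S,4S)-2-{(3S)-6-[(tert-butyldiphenylsilyl)oxy]-3-methyl-1-oxohexan-2-yl}-4-[(4-methoxybenzyl)oxy]-2-methyl-3,4-dihydro-2H-pyran-6-carboxylate | COC(=O)C1=C[C@@H](OCc2ccc(OC)cc2)C[C@](C)(O1)C(C=O)[C@@H](C)CCCO[Si](c3ccccc3)(c4ccccc4)C(C)(C)C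
F4 | step 9 | methyl (2S,4S)-2-{(1E,3S)-1-[(tert-butyldimethylsilyl)oxy]-6-[(tert-butyldiphenylsilyl)oxy]-3-methylhex-1-en-2-yl}-4-[(4-methoxybenzyl)oxy]-2-methyl-3,4-dihydro-2H-pyran-6-carboxylate | COC(=O)C1=C[C@@H](OCc2ccc(OC)cc2)C[C@](C)(O1)/C(=C/O[Si](C)(C)C(C)(C)C)[C@@H](C)CCCO[Si](c3ccccc3)(c4ccccc4)C(C)(C)C
F5 | step 9 | methyl 2-{(1R,2R,6S)-2-[(tert-butyldimethylsilyl)oxy]-3-{(2S)-5-[(tert-butyldiphenylsilyl)oxy]pentan-2-yl}-6-[(4-methoxybenzyl)oxy]-4-methylcyclohex-3-en-1-yl}-2-oxoacetate | COC(=O)C(=O)[C@@H]1[C@@H](OCc2ccc(OC)cc2)CC(C)=C([C@@H](C)CCCO[Si](c3ccccc3)(c4ccccc4)C(C)(C)C)[C@@H]1O[Si](C)(C)C(C)(C)C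
F6 | step 9 | methyl 2-{(1R,2R,6S)-2-[(tert-butyldimethylsilyl)oxy]-3-{(2S)-5-[(tert-butyldiphenylsilyl)oxy]pentan-2-yl}-6-[(4-methoxybenzyl)oxy]-4-methylcyclohex-3-en-1-yl}prop-2-enoate | COC(=O)C(=C)[C@@H]1[C@@H](OCc2ccc(OC)cc2)CC(C)=C([C@@H](C)CCCO[Si](c3ccccc3)(c4ccccc4)C(C)(C)C)[C@@H]1O[Si](C)(C)C(C)(C)C
F7 | step 9 | methyl 2-{(1R,2R,6S)-2-[(tert-butyldimethylsilyl)oxy]-3-{(2S)-5-[(tert-butyldiphenylsilyl)oxy]pentan-2-yl}-6-hydroxy-4-methylcyclohex-3-en-1-yl}prop-2-enoate | COC(=O)C(=C)[C@@H]1[C@@H](O)CC(C)=C([C@@H](C)CCCO[Si](c2ccccc2)(c3ccccc3)C(C)(C)C)[C@@H]1O[Si](C)(C)C(C)(C)C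
F8 | step 9 | 2-{(1R,2R,6S)-2-[(tert-butyldimethylsilyl)oxy]-3-{(2S)-5-[(tert-butyldiphenylsilyl)oxy]pentan-2-yl}-6-hydroxy-4-methylcyclohex-3-en-1-yl}prop-2-enoic acid | OC(=O)C(=C)[C@@H]1[C@@H](O)CC(C)=C([C@@H](C)CCCO[Si](c2ccccc2)(c3ccccc3)C(C)(C)C)[C@@H]1O[Si](C)(C)C(C)(C)C
F9 | step 12 | methyl 2-{(1R,2R,6R)-2-[(tert-butyldimethylsilyl)oxy]-3-{(2S)-5-[(tert-butyldiphenylsilyl)oxy]pentan-2-yl}-6-[(4-methoxybenzyl)oxy]-4-methylcyclohex-3-en-1-yl}-2-hydroxy-3-(trimethylsilyl)propanoate (both carbinol epimers) | COC(=O)C(O)(C[Si](C)(C)C)[C@@H]1[C@H](OCc2ccc(OC)cc2)CC(C)=C([C@@H](C)CCCO[Si](c3ccccc3)(c4ccccc4)C(C)(C)C)[C@@H]1O[Si](C)(C)C(C)(C)C
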